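## Structural features

The target is an achiral diarylmethane: two benzene rings, ring A and ring B, joined only through one sp3 CH2 bridge, so no stereocentre has to be set or protected and none stands next to another. Ring A (target numbering, used for ring positions throughout, while compound names follow benzoate numbering: C1 OH, C2 OMe, C3 OH, C4 bridge, C5 CH2OH, C6 H) is pentasubstituted, with its methoxy group flanked by two phenols and the bridge carbon C4 lying between the C3 phenol and the hydroxymethyl-bearing C5. Ring B (C1' bridge, C2' H, C3' OH, C4' OH, C5' Br, C6' Br) is a catechol with two adjacent bromines, C6'–Br ortho to the bridge and C5'–Br next to the C4' hydroxyl. The fragile groups are the catechol (oxidation to an ortho-quinone by air in base or by oxidants), the C5 hydroxymethyl group (para to the methoxy group, so it ionises in strong acid), and the two aryl C–Br bonds (lost under hydrogenolysis, low-valent metals or halogen–metal exchange). The real difficulty is regiochemical: the bridge must enter ring A at C4, the bromines must land on C5' and C6' only, and four phenols of two kinds must be told apart. The key step uses the innate reactivity of a free 4-alkylcatechol: C6' is para to the C3' hydroxyl and C5' is ortho to the C4' hydroxyl, whereas C2' is wedged between the C3' hydroxyl and the bridge. Ring A is kept silent in that step as an ester diacetate.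

## Logic of the disconnections

**9 ⇒ 7.** No skeletal bond is cut. The C–H bonds of the C5 hydroxymethyl group and the O–H bonds of the two ring A phenols are traced back to a methyl ester and two aryl acetates. These three electron-poor groups are what keeps ring A unreactive in the preceding halogenation, and all three answer to one hydride reagent. The gain is that the brominated material is one operation from the end and no separate deprotection is needed. The forward step must cleave two acetates (passing through 8) and reduce a benzoate while sparing two aryl C–Br bonds, with a work-up that neither oxidises the catechol nor ionises the benzylic alcohol.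

**7 ⇒ 5.** The bonds C6'–Br and C5'–Br are cut, with 6 lying between. These are the carbons that electrophilic bromine attacks by itself in a free 4-alkylcatechol. The gain is that every earlier intermediate is halogen-free, so hydrogenolysis is allowed and ring B can come from a simple, unhalogenated building block. The forward step needs three selectivities: ring B over ring A, C5' over C2' for the second bromine, and a stop at two bromines without oxidising the catechol.

**5 ⇒ 4.** The two O–CH2Ph bonds on ring B are cut. The catechol must be free for the bromination but masked while ring A is acylated, so that the four phenols are split into two sets. The demand is a debenzylation that leaves aryl acetates, the methyl ester and the diarylmethane untouched; hydrogenolysis meets it because no halogen is present yet.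

**4 ⇒ 3.** The two O–acetyl bonds on ring A are cut. This is the point where the deactivating groups are installed, and only the ring A phenols are free at that stage. The demand is a complete acetylation of a hindered phenol (C3–OH, between the methoxy group and the bridge).

**3 ⇒ 1 + 2.** The bond between C4 of ring A and the bridge CH2 is cut. The nucleophile 1 is mirror-symmetric, its two open carbons are equivalent and each is ortho to one hydroxyl and para to the other, and the carbon between the hydroxyls is blocked by the methoxy group. Both pieces are catalogue compounds. The forward step must be a mono-C-benzylation next to an ester, and the benzylic cation must be kept from condensing with its own precursor.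

## Other disconnections considered

**Alternative 1:** The cut runs through ring A itself, at C5–C6 and C3–C4, and returns an oxygenated diene, 1,2-dimethoxy-1,3-bis(trimethylsilyloxy)buta-1,3-diene A2, and an ynone, 4-(tert-butyldimethylsilyloxy)-1-[2,3-dibromo-4,5-bis(methoxymethoxy)phenyl]but-2-yn-1-one A3.
- Forward key step: the CH2 terminus of A2 would bond to the alkyne carbon of A3 beta to the carbonyl (the one carrying the silyloxymethyl group), and the ketene acetal carbon to the alpha carbon. Loss of the acetal methoxy group and of silicon would then aromatise the new ring and give the benzophenone A1.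
- In favour: the polarisation of A2 and A3 is matched, so all five ring A substituents are placed by construction, and the bromines arrive on a building block whose substitution pattern is fixed before the rings are joined.
- Against: A2 is moisture-sensitive and must be made. A3 needs several steps of its own. A1 is one oxidation level too high at the bridge, so a diaryl ketone must be taken down to CH2 next to two C–Br bonds and a benzylic silyl ether that is itself liable to ionic reduction. Three kinds of protecting group must then be removed.
- Comparison, structure: on ring B bromine placement this alternative is the better plan; on ring A regiochemistry the two are equal, since the symmetry of 1 does the same job.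
- Comparison, mechanism: a cycloaddition–elimination with a tetra-oxygenated diene is less well proven than two electrophilic substitutions.
- Comparison, step economy: the chosen plan is clearly shorter and can use hydrogenolysis, which A1 and A3 forbid.

**Alternative 2:** The cut is the ring A bond C4–C5, between the bridge-bearing carbon and the carbon carrying the one-carbon substituent, and unfolds ring A into an open chain, methyl 8-[2,3-dibromo-4,5-bis(methoxymethoxy)phenyl]-5-methoxy-2,4,6-trioxooctanoate A5.
- Forward key step: under mild base the C7 methylene of A5 would add to the C2 keto group of its alpha-keto ester end. Dehydration and enolisation would then give the arene A4, methyl 2-[2,3-dibromo-4,5-bis(methoxymethoxy)benzyl]-3,5-dihydroxy-4-methoxybenzoate.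
- In favour: the substitution pattern of ring A is written into the chain, no ring A protecting group is needed, the bromines are pre-installed, and A4 has the same ester oxidation level as 7, so the end game is comparable.
- Against: A5 has several acidic sites and more than one way to fold (closure through oxygen, Claisen-type closure, aldol at the wrong methylene). The assembly of A5 is itself a regiochemical problem, and its saturated two-carbon link to ring B cannot be made by catalytic hydrogenation because of the C–Br bonds.
- Comparison, structure: better on bromine placement; equal on ring A regiochemistry if the folding obeys.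
- Comparison, mechanism: the folding is a plausible biomimetic aldol but harder to steer than the Friedel–Crafts and bromination steps of the chosen plan.
- Comparison, step economy: the alternative is longer, and it needs an acidic deprotection after the key step that the chosen plan avoids.

**Alternative 3:** Both bonds of the bridge are cut (C4–CH2 and CH2–C1'), giving three components: the mono-pivalate phenol methyl 3-hydroxy-4-methoxy-5-(pivaloyloxy)benzoate A7, [2,3-dibromo-4,5-bis(methoxymethoxy)phenyl]boronic acid A8 and formaldehyde A9.
- Forward key step: the three would condense to the benzodioxaborin A10. On acid activation the O–CH2 bond of A10 would ionise while boron stays bound to the phenol oxygen, and the aryl group would pass from boron to the exocyclic carbon, giving A6, methyl 2-[2,3-dibromo-4,5-bis(methoxymethoxy)benzyl]-3-hydroxy-4-methoxy-5-(pivaloyloxy)benzoate.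
- In favour: the boron template delivers the one-carbon unit only ortho to the free phenol, no free benzylic cation is involved, and the bromines are again pre-installed.
- Against: A7 requires desymmetrising 1 by a statistical mono-acylation. A8 is an ortho-brominated, hindered boronic acid that is hard to make selectively and prone to protodeboronation. The carbon to be attacked in A7 is deactivated by its ortho ester. The methoxymethyl ethers are at risk in the acid activation.
- Comparison, structure: better on bromine placement and on avoiding self-condensation of a benzylic cation; equal on ring A regiochemistry.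
- Comparison, mechanism: the aryl transfer from boron to the exocyclic carbon is less established for such a hindered aryl group than Friedel–Crafts benzylation.
- Comparison, step economy: worse, because of the extra steps to A7 and A8 and the two-stage deprotection.

Key step: step 4

Assumption: 2 is taken as a catalogue compound; if it had to be made, NaBH4 reduction of 3,4-bis(benzyloxy)benzaldehyde would supply it in one extra step.

## Route

**Step 1**
Reactants: 1 methyl 3,5-dihydroxy-4-methoxybenzoate (3 equiv); 2 3,4-bis(benzyloxy)benzyl alcohol
Product: 3 methyl 2-[3,4-bis(benzyloxy)benzyl]-3,5-dihydroxy-4-methoxybenzoate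
Conditions: p-TsOH·H2O (10 mol%), HFIP, 0 °C → rt, slow addition of 2 to 1
Reagents that add atoms: none
Why: Friedel–Crafts benzylation with loss of water: the acid in HFIP ionises 2 to a benzylic cation stabilised by the para benzyloxy group, and the cation is taken by C4 of ring A in 1 (benzoate C2), which is ortho to one hydroxyl and para to the other while the carbon between the hydroxyls is blocked by the methoxy group. The symmetry of 1 makes both open carbons the same, so a single mono-C-benzyl product is expected, and the excess of 1 with slow addition of 2 holds back a second benzylation and self-condensation of the cation with 2.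

**Step 2**
Reactants: 3 methyl 2-[3,4-bis(benzyloxy)benzyl]-3,5-dihydroxy-4-methoxybenzoate
Product: 4 methyl 3,5-diacetoxy-2-[3,4-bis(benzyloxy)benzyl]-4-methoxybenzoate
Conditions: Ac2O (3 equiv), pyridine, DMAP (5 mol%), CH2Cl2, 0 °C → rt
Reagents that add atoms: acetic anhydride CC(=O)OC(C)=O
Why: DMAP-catalysed O-acetylation of both ring A phenols, the only free hydroxyls at this stage; the benzyl ethers, the methyl ester and the diarylmethane are inert, and the acetates are the groups that later switch ring A off towards bromine.

**Step 3**
Reactants: 4 methyl 3,5-diacetoxy-2-[3,4-bis(benzyloxy)benzyl]-4-methoxybenzoate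
Product: 5 methyl 3,5-diacetoxy-2-(3,4-dihydroxybenzyl)-4-methoxybenzoate
Conditions: H2 (1 atm), 10% Pd/C, EtOAc, rt
Reagents that add atoms: none
Why: Heterogeneous hydrogenolysis of the two aryl benzyl ethers; aryl acetates, the methyl ester, the methyl ether and the diarylmethane C–C bonds are not touched, no halogen is present yet, and the aprotic solvent avoids transesterification of the acetates.

**Step 4**
Reactants: 5 methyl 3,5-diacetoxy-2-(3,4-dihydroxybenzyl)-4-methoxybenzoate
Product: 7 methyl 3,5-diacetoxy-2-(2,3-dibromo-4,5-dihydroxybenzyl)-4-methoxybenzoate, via monobromide 6 (not isolated)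
Conditions: Br2 (2.05 equiv), AcOH, 15 °C → rt, dark, argon; aq. Na2S2O3
Reagents that add atoms: bromine BrBr
Why: Each C–Br bond forms by electrophilic aromatic substitution: bromine, polarised by the acetic acid, attacks ring B to give an arenium ion stabilised by a catechol oxygen lone pair, which then loses a proton as HBr. The first bromine should enter at C6', para to the C3' hydroxyl and ortho to the bridge, giving 6; the second should enter at C5', ortho to the C4' hydroxyl and next to the first bromine, giving 7. The closest known reaction type is the bromination of free 4-alkylcatechols with bromine in acetic acid or with bromide, peroxide and NH4VO3 as a bromoperoxidase mimic. No ring is closed and no stereocentre is formed. Ring selectivity rests on ring A: its one open carbon C6 lies between the ester and an acetoxy group, and its oxygen donors are attenuated as acetates, so it is far less nucleophilic than the free catechol. Site selectivity within ring B rests on C2' being squeezed between the C3' hydroxyl and the ortho-substituted benzyl group and being meta to the first bromine, whereas the arenium ion for attack at C5' is helped by the C4' hydroxyl and by the lone pair of the adjacent bromine. Each bromine deactivates the ring for the next, so that with two equivalents the third substitution at the hindered C2' should not compete. Working cold, in the dark and without oxygen suppresses benzylic radical bromination and oxidation to the ortho-quinone, and HBr in acetic acid at room temperature leaves aryl acetates and the aryl methyl ether intact.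

**Step 5**
Reactants: 7 methyl 3,5-diacetoxy-2-(2,3-dibromo-4,5-dihydroxybenzyl)-4-methoxybenzoate
Product: 9 4-(2,3-dibromo-4,5-dihydroxybenzyl)-5-(hydroxymethyl)-2-methoxybenzene-1,3-diol, via tetraphenol ester 8 (not isolated)
Conditions: LiAlH4 (5 equiv), THF, 0 °C → rt, argon; then EtOAc, aq. potassium sodium tartrate/citric acid (pH 4)
Reagents that add atoms: none
Why: Aluminium hydride reduction: the phenolic protons are removed, the aryl acetates are cleaved to phenoxides and ethanol (8 as its aluminate), and the methyl ester, which is meta to both new phenoxides and so not deactivated by conjugation, is reduced to the primary alkoxide. Aryl bromides on electron-rich phenoxide rings should not be attacked by LiAlH4 at or below room temperature, and the buffered, oxygen-free work-up keeps the para-methoxybenzylic alcohol from ionising and the catechol from oxidising.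

## Compound list

1 | methyl 3,5-dihydroxy-4-methoxybenzoate | COC(=O)c1cc(O)c(OC)c(O)c1 | starting material
2 | 3,4-bis(benzyloxy)benzyl alcohol | OCc1ccc(OCc2ccccc2)c(OCc2ccccc2)c1 | starting material
3 | methyl 2-[3,4-bis(benzyloxy)benzyl]-3,5-dihydroxy-4-methoxybenzoate | COC(=O)c1cc(O)c(OC)c(O)c1Cc1ccc(OCc2ccccc2)c(OCc2ccccc2)c1 | intermediate
4 | methyl 3,5-diacetoxy-2-[3,4-bis(benzyloxy)benzyl]-4-methoxybenzoate | COC(=O)c1cc(OC(C)=O)c(OC)c(OC(C)=O)c1Cc1ccc(OCc2ccccc2)c(OCc2ccccc2)c1 | intermediate
5 | methyl 3,5-diacetoxy-2-(3,4-dihydroxybenzyl)-4-methoxybenzoate | COC(=O)c1cc(OC(C)=O)c(OC)c(OC(C)=O)c1Cc1ccc(O)c(O)c1 | intermediate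
6 | methyl 3,5-diacetoxy-2-(2-bromo-4,5-dihydroxybenzyl)-4-methoxybenzoate | COC(=O)c1cc(OC(C)=O)c(OC)c(OC(C)=O)c1Cc1cc(O)c(O)cc1Br | intermediate
7 | methyl 3,5-diacetoxy-2-(2,3-dibromo-4,5-dihydroxybenzyl)-4-methoxybenzoate | COC(=O)c1cc(OC(C)=O)c(OC)c(OC(C)=O)c1Cc1cc(O)c(O)c(Br)c1Br | intermediate
8 | methyl 2-(2,3-dibromo-4,5-dihydroxybenzyl)-3,5-dihydroxy-4-methoxybenzoate | COC(=O)c1cc(O)c(OC)c(O)c1Cc1cc(O)c(O)c(Br)c1Br | intermediate
9 | 4-(2,3-dibromo-4,5-dihydroxybenzyl)-5-(hydroxymethyl)-2-methoxybenzene-1,3-diol | COc1c(O)cc(CO)c(Cc2cc(O)c(O)c(Br)c2Br)c1O | target

## Step count and least certain steps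

Total step count: 5. Longest linear sequence: 5 steps (from 1 or 2 to 9).

**Step 4 (key step).**
- What may go wrong: loss of site control in the second substitution, because C2' and C5' are each ortho to one hydroxyl and the bias between them is steric and modest; a third substitution at C2'; oxidation of the catechol to the ortho-quinone by bromine, followed by tautomerisation towards a quinone methide and attack at the bridge.
- Fallback: the bromines are placed before the rings are joined, where a formyl group fixes their positions. 5-Bromovanillin F1 (purchased) is brominated once more (Br2, Fe powder, AcOH) ortho to the formyl group to give 2,3-dibromo-4-hydroxy-5-methoxybenzaldehyde F2. F2 is demethylated (BBr3, CH2Cl2, −78 °C → rt) to 2,3-dibromo-4,5-dihydroxybenzaldehyde F3 and reduced (NaBH4, THF/H2O, 0 °C) to 2,3-dibromo-4,5-dihydroxybenzyl alcohol F4. F4 ionises readily through its para hydroxyl and is used in place of 2 to benzylate an excess of 1 under the conditions of step 1, which should give 8 as an isolated compound. 8 is then reduced to 9 with LiAlH4 as in step 5. This fallback sets out from 1 and comes back to the route at 8.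

**Step 1.**
- What may go wrong: self-condensation of the benzylic cation with further molecules of 2 (oligomers of the cyclotriveratrylene type), a second benzylation of 3 at its remaining open carbon, and acid-induced loss or migration of a benzyl ether.
- Fallback: the bridge bond is made by cross-coupling instead of a cation. 1 is monobrominated (NBS, MeCN, 0 °C) to methyl 2-bromo-3,5-dihydroxy-4-methoxybenzoate F5 and acetylated (Ac2O, pyridine, DMAP) to methyl 3,5-diacetoxy-2-bromo-4-methoxybenzoate F6. 2 is converted (SOCl2, CH2Cl2, 0 °C) into 3,4-bis(benzyloxy)benzyl chloride F7, and zinc insertion (Zn dust, LiCl, THF) gives [3,4-bis(benzyloxy)benzyl]zinc chloride F8. Negishi coupling of F8 with F6 (Pd(OAc)2, SPhos, THF, rt → 50 °C) should give 4 directly. This fallback sets out from 1 and 2 and comes back to the route at 4.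

**Step 5.**
- What may go wrong: sluggish ester reduction once the substrate is a poorly soluble poly-phenoxide aluminate, hydrodebromination if the mixture is then forced by heating, and ionisation of the product's benzylic alcohol or oxidation of its catechol during work-up.
- Fallback: the hydride step is replaced by hydrolysis and a borane reduction. 7 is saponified (LiOH, degassed THF/H2O, argon, then citric acid), which removes both acetates and the methyl ester and gives 2-(2,3-dibromo-4,5-dihydroxybenzyl)-3,5-dihydroxy-4-methoxybenzoic acid F9. The carboxylic acid of F9 is reduced with BH3·THF (excess, 0 °C → rt, then MeOH and water), a reagent that does not attack aryl bromides, to give 9. This fallback sets out from 7 and comes back to the route at 9.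

## Further compounds

F1 | step 4 | 5-bromovanillin (3-bromo-4-hydroxy-5-methoxybenzaldehyde, purchased) | COc1cc(C=O)cc(Br)c1O
F2 | step 4 | 2,3-dibromo-4-hydroxy-5-methoxybenzaldehyde | O=Cc1cc(OC)c(O)c(Br)c1Br
F3 | step 4 | 2,3-dibromo-4,5-dihydroxybenzaldehyde | O=Cc1cc(O)c(O)c(Br)c1Br
F4 | step 4 | 2,3-dibromo-4,5-dihydroxybenzyl alcohol | OCc1cc(O)c(O)c(Br)c1Br
F5 | step 1 | methyl 2-bromo-3,5-dihydroxy-4-methoxybenzoate | COC(=O)c1cc(O)c(OC)c(O)c1Br
F6 | step 1 | methyl 3,5-diacetoxy-2-bromo-4-methoxybenzoate | COC(=O)c1cc(OC(C)=O)c(OC)c(OC(C)=O)c1Br
F7 | step 1 | 3,4-bis(benzyloxy)benzyl chloride | ClCc1ccc(OCc2ccccc2)c(OCc2ccccc2)c1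
F8 | step 1 | [3,4-bis(benzyloxy)benzyl]zinc chloride | Cl[Zn]Cc1ccc(OCc2ccccc2)c(OCc2ccccc2)c1
F9 | step 5 | 2-(2,3-dibromo-4,5-dihydroxybenzyl)-3,5-dihydroxy-4-methoxybenzoic acid | OC(=O)c1cc(O)c(OC)c(O)c1Cc1cc(O)c(O)c(Br)c1Br
A1 | alternative 1 | [6-({[tert-butyl(dimethyl)silyl]oxy}methyl)-2,4-dihydroxy-3-methoxyphenyl][2,3-dibromo-4,5-bis(methoxymethoxy)phenyl]methanone | COc1c(O)cc(CO[Si](C)(C)C(C)(C)C)c(C(=O)c2cc(OCOC)c(OCOC)c(Br)c2Br)c1O
A2 | alternative 1 | 1,2-dimethoxy-1,3-bis(trimethylsilyloxy)buta-1,3-diene (alkene geometry not specified) | C=C(O[Si](C)(C)C)C(OC)=C(OC)O[Si](C)(C)C
A3 | alternative 1 | 4-(tert-butyldimethylsilyloxy)-1-[2,3-dibromo-4,5-bis(methoxymethoxy)phenyl]but-2-yn-1-one | CC(C)(C)[Si](C)(C)OCC#CC(=O)c1cc(OCOC)c(OCOC)c(Br)c1Br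
A4 | alternative 2 | methyl 2-[2,3-dibromo-4,5-bis(methoxymethoxy)benzyl]-3,5-dihydroxy-4-methoxybenzoate | COC(=O)c1cc(O)c(OC)c(O)c1Cc1cc(OCOC)c(OCOC)c(Br)c1Br
A5 | alternative 2 | methyl 8-[2,3-dibromo-4,5-bis(methoxymethoxy)phenyl]-5-methoxy-2,4,6-trioxooctanoate (racemic, enolisable) | COC(=O)C(=O)CC(=O)C(OC)C(=O)CCc1cc(OCOC)c(OCOC)c(Br)c1Br
A6 | alternative 3 | methyl 2-[2,3-dibromo-4,5-bis(methoxymethoxy)benzyl]-3-hydroxy-4-methoxy-5-(pivaloyloxy)benzoate | COC(=O)c1cc(OC(=O)C(C)(C)C)c(OC)c(O)c1Cc1cc(OCOC)c(OCOC)c(Br)c1Br
A7 | alternative 3 | methyl 3-hydroxy-4-methoxy-5-(pivaloyloxy)benzoate | COC(=O)c1cc(O)c(OC)c(OC(=O)C(C)(C)C)c1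
A8 | alternative 3 | [2,3-dibromo-4,5-bis(methoxymethoxy)phenyl]boronic acid | OB(O)c1cc(OCOC)c(OCOC)c(Br)c1Br
A9 | alternative 3 | formaldehyde | C=O
A10 | alternative 3 | methyl 2-[2,3-dibromo-4,5-bis(methoxymethoxy)phenyl]-8-methoxy-7-(pivaloyloxy)-4H-1,3,2-benzodioxaborine-5-carboxylate | COC(=O)c1cc(OC(=O)C(C)(C)C)c(OC)c2OB(c3cc(OCOC)c(OCOC)c(Br)c3Br)OCc12
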